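The closed, stirred vessel held substrate and reagent at constant temperature, and I had to say how much free target each flask of the row held at the end.

| setting | midnight | noon | south | south-west | south-east | west | north-east |
|---|---|---|---|---|---|---|---|
| substrate | 0.032 M | 0.55 M | 0.025 M | 0.050 M | 0.10 M | 0.20 M | 0.40 M |
| reagent | 0.294 M | 0.294 M | 0.294 M | 0.294 M | 0.294 M | 0.294 M | 0.294 M |
| remark | run made earlier | run made earlier |  |  |  |  |  |
| time |  |  | 20 h | 20 h | 20 h | 20 h | 20 h |

| run | time / h | target / % | substrate / % |
|---|---|---|---|
| midnight | 3.00 | 18.5 | 18.9 |
| midnight | 6.00 | 23.0 | 5.0 |
| midnight | 8.00 | 23.5 | 2.1 |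
| midnight | 12.0 | 26.0 | 0.9 |
| midnight | 15.0 | 24.5 | 0 |
| noon | 1.00 | 3.9 | 68.3 |
| noon | 2.00 | 4.3 | 58.3 |
| noon | 4.00 | 4.7 | 51.7 |
| noon | 8.00 | 4.4 | 49.6 |
| noon | 15.0 | 2.9 | 49.1 |

(readings scatter by 0.5 percentage points)

- in percentages every species weighs as the substrate in it: one idle adduct counts as two
- for target the idle adduct and crystals are counted in
- as a solid, counted per litre of solution: crystals
- steps that have been proposed: crystals <-> target; intermediate A <-> intermediate B; substrate + target <-> idle adduct; reagent + intermediate A <-> target; substrate + reagent <-> intermediate A
- in an amount of target, one idle adduct counts as one target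
- the concentration of target that is asked is that of its free form alone
- "hardly changes" means that all values lie within two and a half points (for a concentration: within two and a half percent of the largest)

- [target] (only what is free in solution) at the end for south, south-west, south-east, west, north-east, in this order
- the course of these numbers from the first flask to the last (rises all the way / falls all the way / hardly changes / rises, then falls / falls, then rises)

The midnight run charged 0.294 M of reagent against 0.032 M of substrate, and its last 3 target readings average 24.7%. Counting one reagent per substrate reacted and one more per target leaves 0.254 M of c(reagent). Dividing the ratio of target to the rest of the reacted substrate by that c(reagent) gave me, as a reading that carries the scatter, 1.29 L mol⁻¹, the split number g.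

I tested that count in the noon run in two ways. The substrate readings show 0.280 M consumed, while the reagent charge, shared out by the count at the last target reading, allows 0.278 M. The two agreed, so I trusted the count and took reagent as the limiting reagent in the noon run.

For south-east, the count and g together leave c(reagent) at 0.174 M, so the target share is 18.3% and the target 0.0183 M. Along the row the charge grows while the share shrinks, and north-east charges 0.40 M of substrate against 0.294 M of reagent, so I expected a rise and then a fall.

The forecast gave 0.0061 M, 0.0118 M, 0.019 M, 0.021 M and 0.009 M, course rises, then falls, on this ground: “Its yield therefore depends on leftover reagent.” Its south-east value of 0.019 M stands a little above my 0.0183 M.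

The flasks gave 0.00650 M, 0.0119 M, 0.0196 M, 0.0222 M and 0.0101 M, course rises, then falls, with the turn at a substrate charge of 0.17 M.

    crystals ⇌ target, rate k1*(cs1 - [target]) while solid is left; crystals form when [target] > cs1 (solubility = 0.0580 M, k = 0.351 min⁻¹)
    intermediate A ⇌ intermediate B (K = 25.0, k = 0.0499 min⁻¹)
    substrate + target ⇌ idle adduct, settled at all times (K = 2.50 L mol⁻¹)
    reagent + intermediate A ⇌ target (K = 36.0 L mol⁻¹, k = 0.0562 L mol⁻¹ min⁻¹)
    substrate + reagent ⇌ intermediate A (K = 26.5 L mol⁻¹, k = 0.0341 L mol⁻¹ min⁻¹)

In south at the end, the step between reagent plus intermediate A and target had, by that step alone and both ways together, a relaxation half-life of 0.706 h, short against the 20 h of the run, and g at the 0.263 M of reagent standing there gives 0.00632 M of target against 0.00650 M found. In west, target stood at 11.3% after 20.0 h, and after 200 h g at the 0.0781 M of reagent left gives 9.15% where the flask held 9.66%.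

(The runs come from a simulation with constants of no real substance.)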